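The enzyme in the flask is charged at 25 µM against 35 mM of substrate, far less, so each enzyme must work through many substrates, and its pace is what I watch.

| flask | substrate | enzyme | remark | time |
|---|---|---|---|---|
| summer | 35 mM | 35 µM | run made earlier |  |
| spring | 35 mM | 55 µM | run made earlier |  |
| flask | 35 mM | 25 µM |  | 15 h |

| run | time / h | target / % | substrate / % |
|---|---|---|---|
| summer | 0.417 | 37.3 | 61.5 |
| summer | 1.00 | 80.6 | 15.1 |
| summer | 2.50 | 37.9 | 0.6 |
| summer | 5.00 | 5.0 | 0 |
| summer | 12.0 | 0 | 0.1 |
| spring | 0.417 | 58.0 | 41.9 |
| spring | 1.00 | 72.3 | 1.4 |
| spring | 2.50 | 12.5 | 0 |
| spring | 5.00 | 0 | 0.6 |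
| spring | 12.0 | 0 | 0 |

(scatter of a reading: 0.5 percentage points)

* time, not beyond 15 h, at which the flask holds most target
* the amount of target, in percent of the substrate charged, at that time



Free and bound enzyme together make up the enzyme charged, so I reckon the rate per enzyme charged. From the summer reading at 0.417 h I get 923 h⁻¹, the turnover number: substrate consumed per hour for each enzyme charged. The spring reading at that time gives 887 h⁻¹.

In the first stretch I expect target in the flask to rise as substrate falls, since in the summer run the two still add up to 98.8% at that reading. In the middle, the turnover number lets the flask's enzyme work through its charge in a clearing time of 1.52 h. I place the peak a little later, because the summer pace between its first two readings is 796 h⁻¹, lower than the first. Toward the end, the summer fall of target from 2.50 h to 5.00 h, scaled to the flask's enzyme, reads as a half-life of 1.20 h, shorter than the 15 h allowed, so the moment to catch is the peak.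

The forecast gives 1.65 h and 84%, holding that “the slowing substrate feed matches target loss”; its time is later than my clearing time.

The flask peaks at 1.67 h with 85.8% of target, 1.10 times my clearing time. The forecast's time belongs to this enzyme charge: in a flask with twice the enzyme and the other amounts as they are, my clearing time becomes 0.758 h and the peak of target stands at 0.835 h.

    substrate + enzyme ⇌ complex (K = 640 M⁻¹, k = 1.40 × 10⁵ M⁻¹ min⁻¹)
    complex ⇌ enzyme + target (K = 0.0940 M, k = 16.0 min⁻¹)
    enzyme + target → enzyme + over-reaction product (k = 400 M⁻¹ min⁻¹)

At 0.782 h, target in the flask is made 23.9 times faster than it is used up. The half-life of target by the over-reaction step alone, with enzyme as charged, is 1.2 h, shorter than the 15 h allowed, and at 15.0 h target stands at 0.0503%.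

The readings come from a simulation with constants of no real substance; scatter was added.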